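**Plan**

- Retrosynthesis: the aryl ether C–O bond is cut first (Mitsunobu, umbelliferone). Next comes the ring bond C2–C3 of the cyclohexene, between the CH that carries the CH2OAr carbon and the methyl-bearing alkene carbon. Then the C3=C4 alkene (Wittig) and the bond from C2 to the CH2O carbon (one-carbon homologation) are cut, which leads back to an acyclic acid–aldehyde.
- Enabling feature: ring carbon C2 is alpha to the exocyclic carbon that ends as CH2OAr, so with that carbon at the ester level C2 is an enolate carbon. Its ring neighbour C3 is an sp2 carbon that can enter as a (Z)-alkenyl iodide. A palladium enolate–alkenyl iodide coupling therefore closes the six-membered carbocycle with the C3=C4 alkene already in place.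
- Forward: (S)-carvone gives C6 (isopropenyl) and, by two enolate alkylations, the quaternary C1. Epoxidation and periodic acid cleavage open the carbocycle. Stork–Zhao olefination and Arndt–Eistert homologation give the cyclisation substrate. After ring closure come reduction, Mitsunobu etherification, desilylation and oxidation.
- Stereochemistry: C6 comes from the chiral pool, C1 from alkylation anti to isopropenyl, and C2 from kinetic protonation of the product dienolate anti to the pseudo-axial C1 methyl.

Key step: step 9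

Remark: ring positions are numbered as in the target name (C1 quaternary carbon, C2 CH–CH2OAr, C3 methyl-bearing alkene carbon, C4 =CH, C5 CH2, C6 CH–isopropenyl); TBDPS = tert-butyldiphenylsilyl.

**Route**

Step 1
Reactants: 1 3-iodopropan-1-ol
Product: 2 tert-butyl(3-iodopropoxy)diphenylsilane
Conditions: t-BuPh2SiCl, imidazole, DMF, rt
Reagents that add atoms: tert-butyl(chloro)diphenylsilane, CC(C)(C)[Si](Cl)(c1ccccc1)c1ccccc1
Why: silylation of a primary alcohol with a silyl chloride and imidazole is routine and gives an alkylating agent whose oxygen function should survive base, periodic acid, hydride and Mitsunobu conditions and be released by fluoride at the end.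

Step 2
Reactants: 3 (S)-(+)-carvone
Product: 5 (5S)-2,6-dimethyl-5-(prop-1-en-2-yl)cyclohex-2-en-1-one (6-methylcarvone; both C6 epimers), via lithium enolate 4 (not isolated)
Conditions: LiN(i-Pr)2, THF, −78 °C; MeI, −78 to 0 °C
Reagents that add atoms: iodomethane, CI
Why: kinetic deprotonation at the alpha-prime CH2 and C-methylation of the cross-conjugated enolate is the standard enolate alkylation of carvone, and the configuration of the new centre does not matter because it is made planar again in step 3.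

Step 3
Reactants: 5 6-methylcarvone; 2 tert-butyl(3-iodopropoxy)diphenylsilane
Product: 7 (5R,6R)-6-{3-[tert-butyl(diphenyl)silyl]oxypropyl}-2,6-dimethyl-5-(prop-1-en-2-yl)cyclohex-2-en-1-one, via lithium enolate 6 (not isolated)
Conditions: LiN(i-Pr)2, THF, −78 °C; 2, DMPU, −78 °C to rt
Reagents that add atoms: none
Why: enolate alkylation of the tetrasubstituted alpha-prime enolate should occur on the face opposite the neighbouring isopropenyl group (the usual outcome for 6-substituted carvone enolates), which sets the quaternary centre with methyl cis and the chain trans to isopropenyl.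

Step 4
Reactants: 7 dialkylated enone
Product: 8 (3R,4R)-3-{3-[tert-butyl(diphenyl)silyl]oxypropyl}-1,3-dimethyl-4-(prop-1-en-2-yl)-7-oxabicyclo[4.1.0]heptan-2-one (epoxide diastereomers)
Conditions: H2O2 (30% aq), NaOH, MeOH, 0 °C
Reagents that add atoms: hydrogen peroxide, OO
Why: Weitz–Scheffer nucleophilic epoxidation attacks only the electron-poor enone C=C and leaves the isopropenyl group alone, and the epoxide configuration is irrelevant because both epoxide carbons lose their stereochemistry in step 5.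

Step 5
Reactants: 8 epoxy ketone
Product: 9 (2R,3R)-2-{3-[tert-butyl(diphenyl)silyl]oxypropyl}-2,4-dimethyl-3-(2-oxoethyl)pent-4-enoic acid
Conditions: H5IO6, THF/H2O, 0 °C to rt
Reagents that add atoms: water, O
Why: periodic acid opens the alpha,beta-epoxy ketone hydrolytically and cleaves the resulting ketol/1,2-dicarbonyl array (glycol-type cleavage), so the methyl-bearing carbon leaves as acetic acid while the acid stays on the quaternary carbon and the aldehyde on the side-chain methylene, with both stereocentres and the isolated alkene untouched.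

Step 6
Reactants: 9 aldehyde acid
Product: 11 (2R,3R,5Z)-2-{3-[tert-butyl(diphenyl)silyl]oxypropyl}-6-iodo-2-methyl-3-(prop-1-en-2-yl)hept-5-enoic acid, via sodium carboxylate 10 (not isolated)
Conditions: NaN(SiMe3)2 (1 equiv), THF, −78 °C; then Ph3P=C(I)CH3 [from EtPPh3I, n-BuLi, I2, NaN(SiMe3)2], THF, −78 °C to rt; aqueous HCl work-up
Reagents that add atoms: (1-iodoethyl)triphenylphosphonium iodide, CC(I)[P+](c1ccccc1)(c1ccccc1)c1ccccc1.[I-]
Why: the Stork–Zhao variant of the Wittig reaction with the alpha-iodo ylide turns aldehydes into (Z)-2-iodoalk-2-enes with iodine cis to the chain, which restores the methyl-bearing alkene carbon as an alkenyl iodide in the geometry needed for ring closure while the acid is masked in the flask as its carboxylate.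

Step 7
Reactants: 11 iodo acid
Product: 13 (3R,4R,6Z)-3-{3-[tert-butyl(diphenyl)silyl]oxypropyl}-1-diazo-7-iodo-3-methyl-4-(prop-1-en-2-yl)oct-6-en-2-one, via acid chloride 12 (not isolated)
Conditions: (COCl)2, DMF (cat.), CH2Cl2, 0 °C; then CH2N2, Et3N, Et2O, 0 °C
Reagents that add atoms: diazomethane, C=[N+]=[N-]
Why: acylation of diazomethane by the acid chloride (first half of the Arndt–Eistert homologation) is known for alpha-quaternary acids and should not affect the stereocentres, the alkenyl iodide or the silyl ether.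

Step 8
Reactants: 13 diazoketone
Product: 15 methyl (3S,4R,6Z)-3-{3-[tert-butyl(diphenyl)silyl]oxypropyl}-7-iodo-3-methyl-4-(prop-1-en-2-yl)oct-6-enoate, via ketene 14 (not isolated)
Conditions: PhCO2Ag (cat.), Et3N, MeOH, rt
Reagents that add atoms: methanol, CO
Why: silver-catalysed Wolff rearrangement shifts the fully substituted carbon with retention of configuration to give a ketene that methanol traps as the homologous ester, so the future ring carbon C2 now sits between the quaternary carbon and the ester carbonyl.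

Step 9
Reactants: 15 iodo ester
Product: 18 methyl (1R,5R,6R)-6-{3-[tert-butyl(diphenyl)silyl]oxypropyl}-2,6-dimethyl-5-(prop-1-en-2-yl)cyclohex-2-ene-1-carboxylate, via lithium ester enolate 16 (not isolated), via lithium dienolate 17 (not isolated)
Conditions: LiN(SiMe3)2 (2.5 equiv), Pd2(dba)3 (5 mol %), P(t-Bu)3 (12 mol %), toluene, rt to 50 °C; then AcOH, THF, −78 °C
Reagents that add atoms: none
Why: Deprotonation of the only ester gives enolate 16, zerovalent palladium inserts into the (Z)-alkenyl C–I bond, and the resulting alkenylpalladium enolate reductively eliminates to form the C2–C3 bond. The closest known reaction type is the palladium-catalysed alpha-alkenylation (and arylation) of ester enolates in its intramolecular form. The six-membered carbocycle is closed by C(sp3)–C(sp2) reductive elimination from a seven-membered palladacycle, with the alkene ending endocyclic, which requires the Z geometry of the iodide (iodine cis to the chain). The new stereocentre C2 is not left to the bond-forming event: the product is more acidic than 15, the excess amide converts it into the extended enolate 17, and kinetic alpha-protonation at −78 °C from the face opposite the pseudo-axial C1 methyl (C6 isopropenyl pseudo-equatorial) should place the ester cis to that methyl, so both C2 epimers converge. The step needs alpha- over gamma-protonation (kinetic protonation of dienolates is alpha-selective and keeps the C3=C4 alkene out of conjugation) and no Claisen condensation, which is secured because the future acid carbon is carried as a silyl ether and no second ester is present.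

Step 10
Reactants: 18 cyclohexene ester
Product: 19 [(1R,5R,6R)-6-{3-[tert-butyl(diphenyl)silyl]oxypropyl}-2,6-dimethyl-5-(prop-1-en-2-yl)cyclohex-2-en-1-yl]methanol
Conditions: LiAlH4, THF, 0 °C
Reagents that add atoms: none
Why: hydride reduction of the hindered ester to the primary alcohol proceeds without base-mediated equilibration, so the C2 configuration is fixed once the carbonyl is gone.

Step 11
Reactants: 19 primary alcohol; 20 umbelliferone (7-hydroxy-2H-chromen-2-one)
Product: 21 7-{[(1R,5R,6R)-6-{3-[tert-butyl(diphenyl)silyl]oxypropyl}-2,6-dimethyl-5-(prop-1-en-2-yl)cyclohex-2-en-1-yl]methoxy}-2H-chromen-2-one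
Conditions: PPh3, DIAD, THF, 0 °C to rt
Reagents that add atoms: none
Why: Mitsunobu etherification joins the acidic coumarin phenol to the primary carbinol carbon under neutral conditions that leave the lactone and the alkenes untouched, and no stereocentre is involved.

Step 12
Reactants: 21 silyl ether
Product: 22 7-{[(1R,5R,6R)-6-(3-hydroxypropyl)-2,6-dimethyl-5-(prop-1-en-2-yl)cyclohex-2-en-1-yl]methoxy}-2H-chromen-2-one
Conditions: Bu4NF, THF, rt
Reagents that add atoms: none
Why: fluoride cleaves the silyl ether selectively, and the aryl ether, lactone and alkenes are stable to it.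

Step 13
Reactants: 22 primary alcohol
Product: 23 3-[(1R,2R,6R)-1,3-dimethyl-2-{[(2-oxo-2H-chromen-7-yl)oxy]methyl}-6-(prop-1-en-2-yl)cyclohex-3-en-1-yl]propanoic acid (target)
Conditions: TEMPO (cat.), PhI(OAc)2, MeCN/H2O, rt
Reagents that add atoms: water, O
Why: the oxoammonium-mediated oxidation of an unhindered primary alcohol through the aldehyde hydrate to the acid is mild and should tolerate the isolated alkenes, the aryl ether and the coumarin.

**Compound list**

1 | 3-iodopropan-1-ol | OCCCI | starting material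
2 | tert-butyl(3-iodopropoxy)diphenylsilane | ICCCO[Si](c1ccccc1)(c1ccccc1)C(C)(C)C | intermediate
3 | (S)-(+)-carvone, (5S)-2-methyl-5-(prop-1-en-2-yl)cyclohex-2-en-1-one | C=C(C)[C@H]1CC=C(C)C(=O)C1 | starting material
4 | lithium alpha-prime enolate of carvone | C=C(C)[C@H]1CC=C(C)C([O-])=C1.[Li+] | intermediate
5 | (5S)-2,6-dimethyl-5-(prop-1-en-2-yl)cyclohex-2-en-1-one (C6 epimers) | C=C(C)[C@H]1CC=C(C)C(=O)C1C | intermediate
6 | lithium enolate of 5 | C=C(C)[C@H]1CC=C(C)C([O-])=C1C.[Li+] | intermediate
7 | (5R,6R)-6-{3-[tert-butyl(diphenyl)silyl]oxypropyl}-2,6-dimethyl-5-(prop-1-en-2-yl)cyclohex-2-en-1-one | C=C(C)[C@H]1CC=C(C)C(=O)[C@]1(C)CCCO[Si](c2ccccc2)(c2ccccc2)C(C)(C)C | intermediate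
8 | (3R,4R)-3-{3-[tert-butyl(diphenyl)silyl]oxypropyl}-1,3-dimethyl-4-(prop-1-en-2-yl)-7-oxabicyclo[4.1.0]heptan-2-one (epoxide diastereomers) | C=C(C)[C@H]1CC2OC2(C)C(=O)[C@]1(C)CCCO[Si](c3ccccc3)(c3ccccc3)C(C)(C)C | intermediate
9 | (2R,3R)-2-{3-[tert-butyl(diphenyl)silyl]oxypropyl}-2,4-dimethyl-3-(2-oxoethyl)pent-4-enoic acid | C=C(C)[C@@H](CC=O)[C@@](C)(CCCO[Si](c1ccccc1)(c1ccccc1)C(C)(C)C)C(=O)O | intermediate
10 | sodium carboxylate of 9 | C=C(C)[C@@H](CC=O)[C@@](C)(CCCO[Si](c1ccccc1)(c1ccccc1)C(C)(C)C)C(=O)[O-].[Na+] | intermediate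
11 | (2R,3R,5Z)-2-{3-[tert-butyl(diphenyl)silyl]oxypropyl}-6-iodo-2-methyl-3-(prop-1-en-2-yl)hept-5-enoic acid | C=C(C)[C@@H](C/C=C(\I)C)[C@@](C)(CCCO[Si](c1ccccc1)(c1ccccc1)C(C)(C)C)C(=O)O | intermediate
12 | acid chloride of 11 | C=C(C)[C@@H](C/C=C(\I)C)[C@@](C)(CCCO[Si](c1ccccc1)(c1ccccc1)C(C)(C)C)C(=O)Cl | intermediate
13 | (3R,4R,6Z)-3-{3-[tert-butyl(diphenyl)silyl]oxypropyl}-1-diazo-7-iodo-3-methyl-4-(prop-1-en-2-yl)oct-6-en-2-one | C=C(C)[C@@H](C/C=C(\I)C)[C@@](C)(CCCO[Si](c1ccccc1)(c1ccccc1)C(C)(C)C)C(=O)C=[N+]=[N-] | intermediate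
14 | ketene from Wolff rearrangement of 13 | C=C(C)[C@@H](C/C=C(\I)C)[C@@](C)(CCCO[Si](c1ccccc1)(c1ccccc1)C(C)(C)C)C=C=O | intermediate
15 | methyl (3S,4R,6Z)-3-{3-[tert-butyl(diphenyl)silyl]oxypropyl}-7-iodo-3-methyl-4-(prop-1-en-2-yl)oct-6-enoate | C=C(C)[C@@H](C/C=C(\I)C)[C@@](C)(CCCO[Si](c1ccccc1)(c1ccccc1)C(C)(C)C)CC(=O)OC | intermediate
16 | lithium enolate of ester 15 | C=C(C)[C@@H](C/C=C(\I)C)[C@@](C)(CCCO[Si](c1ccccc1)(c1ccccc1)C(C)(C)C)C=C([O-])OC.[Li+] | intermediate
17 | lithium dienolate of ester 18 | C=C(C)[C@H]1CC=C(C)C(=C([O-])OC)[C@]1(C)CCCO[Si](c2ccccc2)(c2ccccc2)C(C)(C)C.[Li+] | intermediate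
18 | methyl (1R,5R,6R)-6-{3-[tert-butyl(diphenyl)silyl]oxypropyl}-2,6-dimethyl-5-(prop-1-en-2-yl)cyclohex-2-ene-1-carboxylate | C=C(C)[C@H]1CC=C(C)[C@@H](C(=O)OC)[C@]1(C)CCCO[Si](c2ccccc2)(c2ccccc2)C(C)(C)C | intermediate
19 | [(1R,5R,6R)-6-{3-[tert-butyl(diphenyl)silyl]oxypropyl}-2,6-dimethyl-5-(prop-1-en-2-yl)cyclohex-2-en-1-yl]methanol | C=C(C)[C@H]1CC=C(C)[C@@H](CO)[C@]1(C)CCCO[Si](c2ccccc2)(c2ccccc2)C(C)(C)C | intermediate
20 | umbelliferone, 7-hydroxy-2H-chromen-2-one | Oc1ccc2ccc(=O)oc2c1 | starting material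
21 | 7-{[(1R,5R,6R)-6-{3-[tert-butyl(diphenyl)silyl]oxypropyl}-2,6-dimethyl-5-(prop-1-en-2-yl)cyclohex-2-en-1-yl]methoxy}-2H-chromen-2-one | C=C(C)[C@H]1CC=C(C)[C@@H](COc2ccc3ccc(=O)oc3c2)[C@]1(C)CCCO[Si](c4ccccc4)(c4ccccc4)C(C)(C)C | intermediate
22 | 7-{[(1R,5R,6R)-6-(3-hydroxypropyl)-2,6-dimethyl-5-(prop-1-en-2-yl)cyclohex-2-en-1-yl]methoxy}-2H-chromen-2-one | C=C(C)[C@H]1CC=C(C)[C@@H](COc2ccc3ccc(=O)oc3c2)[C@]1(C)CCCO | intermediate
23 | 3-[(1R,2R,6R)-1,3-dimethyl-2-{[(2-oxo-2H-chromen-7-yl)oxy]methyl}-6-(prop-1-en-2-yl)cyclohex-3-en-1-yl]propanoic acid | C=C(C)[C@H]1CC=C(C)[C@@H](COc2ccc3ccc(=O)oc3c2)[C@]1(C)CCC(=O)O | target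

**Step count**

Total steps: 13. Longest linear sequence: 12 (steps 2 to 13, from (S)-carvone).

**Steps most likely to fail, with fallbacks**

Step 9 (ring closure). Reductive elimination at the congested enolate carbon next to the quaternary centre may be slow. The excess base may then dehydroiodinate or protodeiodinate the alkenyl iodide, and the alkene may drift into conjugation or the protonation may give poor facial selectivity at C2. The fallback sets out from ester 15 and returns at alcohol 19, using a radical ring closure in which the geometry of the alkenyl halide no longer matters. Reduction of 15 with (i-Bu)2AlH at −78 °C should give the aldehyde (3S,4R,6Z)-3-{3-[tert-butyl(diphenyl)silyl]oxypropyl}-7-iodo-3-methyl-4-(prop-1-en-2-yl)oct-6-enal F1. Treatment with t-BuMe2SiOTf and Et3N should give its tert-butyldimethylsilyl enol ether F2 as an E/Z mixture. With Bu3SnH and AIBN in benzene at 80 °C the alkenyl radical should add 6-exo to the enol ether carbon; the alpha-silyloxy radical is then reduced to tert-butyl{[(1R,5R,6R)-6-{3-[tert-butyl(diphenyl)silyl]oxypropyl}-2,6-dimethyl-5-(prop-1-en-2-yl)cyclohex-2-en-1-yl]methoxy}dimethylsilane F3, with C2 set irreversibly through a chair-like transition state with the enol ether equatorial. Methanolysis with pyridinium tosylate should remove only the primary tert-butyldimethylsilyl group and give 19.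

Step 3 (second alkylation). C-alkylation of the hindered tetrasubstituted enolate by an unactivated primary iodide may be sluggish, and proton transfer or O-alkylation may compete. The fallback sets out from 5 and returns at 7, replacing the alkylation by a Lewis-acid conjugate addition. LiN(i-Pr)2 and Me3SiCl should give the trimethylsilyl dienol ether of 5 F4. Mukaiyama–Michael addition to acrolein (TiCl4, CH2Cl2, −78 °C), again anti to isopropenyl, should give 3-[(1R,6R)-1,3-dimethyl-2-oxo-6-(prop-1-en-2-yl)cyclohex-3-en-1-yl]propanal F5. NaBH4 in MeOH at −78 °C should reduce only the aldehyde to (5R,6R)-6-(3-hydroxypropyl)-2,6-dimethyl-5-(prop-1-en-2-yl)cyclohex-2-en-1-one F6, and silylation with t-BuPh2SiCl and imidazole gives 7.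

Step 5 (oxidative ring opening). Hydrolytic opening of the electron-poor epoxy ketone may be incomplete under periodic acid, or the prolonged acid exposure may start to remove the silyl ether. The fallback sets out from 7 and returns at 11, going through the alcohol oxidation level. Luche reduction (NaBH4, CeCl3, MeOH) should give the allylic alcohol (5R,6R)-6-{3-[tert-butyl(diphenyl)silyl]oxypropyl}-2,6-dimethyl-5-(prop-1-en-2-yl)cyclohex-2-en-1-ol F7. Hydroxyl-directed epoxidation (VO(acac)2, t-BuOOH) should give the epoxy alcohol F8, which opens far more readily; with H5IO6 it should be cleaved twice to the dialdehyde (2R,3R)-2-{3-[tert-butyl(diphenyl)silyl]oxypropyl}-2,4-dimethyl-3-(2-oxoethyl)pent-4-enal F9. One equivalent of the Stork–Zhao ylide should react at the unhindered aldehyde only and give (2R,3R,5Z)-2-{3-[tert-butyl(diphenyl)silyl]oxypropyl}-6-iodo-2-methyl-3-(prop-1-en-2-yl)hept-5-enal F10. Pinnick oxidation (NaClO2, NaH2PO4, 2-methylbut-2-ene) then gives 11.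

**Further compounds**

F1 | step 9 | (3S,4R,6Z)-3-{3-[tert-butyl(diphenyl)silyl]oxypropyl}-7-iodo-3-methyl-4-(prop-1-en-2-yl)oct-6-enal | C=C(C)[C@@H](C/C=C(\I)C)[C@@](C)(CCCO[Si](c1ccccc1)(c1ccccc1)C(C)(C)C)CC=O
F2 | step 9 | tert-butyldimethylsilyl enol ether of F1 (E/Z mixture) | C=C(C)[C@@H](C/C=C(\I)C)[C@@](C)(CCCO[Si](c1ccccc1)(c1ccccc1)C(C)(C)C)C=CO[Si](C)(C)C(C)(C)C
F3 | step 9 | tert-butyl{[(1R,5R,6R)-6-{3-[tert-butyl(diphenyl)silyl]oxypropyl}-2,6-dimethyl-5-(prop-1-en-2-yl)cyclohex-2-en-1-yl]methoxy}dimethylsilane | C=C(C)[C@H]1CC=C(C)[C@@H](CO[Si](C)(C)C(C)(C)C)[C@]1(C)CCCO[Si](c2ccccc2)(c2ccccc2)C(C)(C)C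
F4 | step 3 | trimethylsilyl dienol ether of 5 | C=C(C)[C@H]1CC=C(C)C(O[Si](C)(C)C)=C1C
F5 | step 3 | 3-[(1R,6R)-1,3-dimethyl-2-oxo-6-(prop-1-en-2-yl)cyclohex-3-en-1-yl]propanal | C=C(C)[C@H]1CC=C(C)C(=O)[C@]1(C)CCC=O
F6 | step 3 | (5R,6R)-6-(3-hydroxypropyl)-2,6-dimethyl-5-(prop-1-en-2-yl)cyclohex-2-en-1-one | C=C(C)[C@H]1CC=C(C)C(=O)[C@]1(C)CCCO
F7 | step 5 | (5R,6R)-6-{3-[tert-butyl(diphenyl)silyl]oxypropyl}-2,6-dimethyl-5-(prop-1-en-2-yl)cyclohex-2-en-1-ol (carbinol epimers) | C=C(C)[C@H]1CC=C(C)C(O)[C@]1(C)CCCO[Si](c2ccccc2)(c2ccccc2)C(C)(C)C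
F8 | step 5 | (3R,4R)-3-{3-[tert-butyl(diphenyl)silyl]oxypropyl}-1,3-dimethyl-4-(prop-1-en-2-yl)-7-oxabicyclo[4.1.0]heptan-2-ol | C=C(C)[C@H]1CC2OC2(C)C(O)[C@]1(C)CCCO[Si](c3ccccc3)(c3ccccc3)C(C)(C)C
F9 | step 5 | (2R,3R)-2-{3-[tert-butyl(diphenyl)silyl]oxypropyl}-2,4-dimethyl-3-(2-oxoethyl)pent-4-enal | C=C(C)[C@@H](CC=O)[C@@](C)(CCCO[Si](c1ccccc1)(c1ccccc1)C(C)(C)C)C=O
F10 | step 5 | (2R,3R,5Z)-2-{3-[tert-butyl(diphenyl)silyl]oxypropyl}-6-iodo-2-methyl-3-(prop-1-en-2-yl)hept-5-enal | C=C(C)[C@@H](C/C=C(\I)C)[C@@](C)(CCCO[Si](c1ccccc1)(c1ccccc1)C(C)(C)C)C=O
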